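## Retrosynthetic overview

1. The target comes from a protected flavone by BCl3 removal of two isopropyl ethers (O5, O7) and one benzyl ether (O4′); the 6-OMe is kept.
2. Ring C (the pyranone) is closed last by 6-endo attack of the C8a hydroxyl, freed from a MOM ether, on an aryl ynone; O5 is still an isopropyl ether, so only the 6-methoxy-8-pyrrolidinyl isomer can form.
3. The ynone comes from a second MOM-directed ortho-lithiation of ring A and an alkynyl Weinreb amide that carries ring B.
4. The pyrrolidine ring is made first: the ortho-lithiated, mirror-symmetric ring A adds to the (S)-tert-butanesulfinyl imine of 4-chlorobutanal (sets the (R) centre), the N anion closes the ring, then N–S is exchanged for N–Me.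
5. Ring A comes from 2-methoxyresorcinol by O-isopropylation, Ir-catalysed C–H borylation/oxidation at C5 and MOM protection. Ring order: pyrrolidine, then pyranone; rings A and B are bought as benzenes.

Assumptions: the stereocentre in the SMILES is read as (R). Compounds 1, 6, 7 and 14 are bought (6 can also be freed from its commercial dimethyl acetal just before use). The facial sense in step 5 is predicted from the open transition-state model for an organolithium in THF; the configuration of 11 is confirmed by crystallography before material is carried on.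

## Route

Step 1
Reactants: 1 2-methoxybenzene-1,3-diol (2-methoxyresorcinol)
Product: 2 2-methoxy-1,3-di(propan-2-yloxy)benzene
Conditions: 2-bromopropane (3 equiv), K2CO3, DMF, 70 °C
Reagents that add atoms: 2-bromopropane, CC(C)Br
Why: Williamson ether synthesis on both phenols; isopropyl ethers survive BuLi and HCl and are later cleaved by BCl3 in preference to the methyl ether.

Step 2
Reactants: 2 2-methoxy-1,3-di(propan-2-yloxy)benzene
Product: 4 4-methoxy-3,5-di(propan-2-yloxy)phenol, via aryl pinacol boronate 3 (not isolated)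
Conditions: [Ir(OMe)(cod)]2 (1.5 mol%), 4,4′-di-tert-butyl-2,2′-bipyridine (3 mol%), B2pin2 (0.55 equiv), THF, 80 °C; then KHSO5 (as the triple salt 2KHSO5·KHSO4·K2SO4), acetone/H2O, 0 °C, 10 min
Reagents that add atoms: potassium peroxymonosulfate (KHSO5), [K+].[O-]S(=O)(=O)OO
Why: Sterically controlled Ir-catalysed C–H borylation takes the only ring C–H with no ortho substituent (C5), and the boronate is oxidised in the same pot to the phenol (one-pot borylation/oxidation).

Step 3
Reactants: 4 4-methoxy-3,5-di(propan-2-yloxy)phenol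
Product: 5 2-methoxy-5-(methoxymethoxy)-1,3-di(propan-2-yloxy)benzene
Conditions: MOMCl, i-Pr2NEt, CH2Cl2, 0 °C → rt
Reagents that add atoms: chloromethyl methyl ether, COCCl
Why: O-alkylation of the phenol (MOM ether formation) marks the future O1 apart from O5/O7 and installs the directing group for both later ortho-lithiations.

Step 4
Reactants: 6 4-chlorobutanal; 7 (S)-2-methylpropane-2-sulfinamide
Product: 8 (S)-N-[(E)-4-chlorobutylidene]-2-methylpropane-2-sulfinamide
Conditions: CuSO4 (anhydrous), CH2Cl2, rt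
Reagents that add atoms: none
Why: Ellman condensation of an aldehyde with tert-butanesulfinamide gives the E sulfinimine, with the sulfur stereocentre carried over unchanged.

Step 5
Reactants: 5 2-methoxy-5-(methoxymethoxy)-1,3-di(propan-2-yloxy)benzene; 8 (S)-N-[(E)-4-chlorobutylidene]-2-methylpropane-2-sulfinamide
Product: 11 (2R)-1-[(S)-tert-butylsulfinyl]-2-[3-methoxy-6-(methoxymethoxy)-2,4-di(propan-2-yloxy)phenyl]pyrrolidine, via aryllithium 9 (not isolated), via N-lithio sulfinamide adduct 10 (not isolated)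
Conditions: n-BuLi (1.05 equiv), THF, 0 °C, 1 h; then 8 (1.2 equiv), −78 °C, 2 h; then −78 °C → rt, 12 h
Reagents that add atoms: none
Why: Directed ortho-metalation at one of the two equivalent ring C–H bonds gives the internally chelated aryllithium, which adds 1,2 to the Ellman sulfinimine through the open transition state (attack anti to tert-butyl on the s-cis imine, so the (S)-sulfinyl group sets the (R) carbon), and the lithium sulfinamide then closes the pyrrolidine by intramolecular SN2 on the primary chloride, the minor diastereomer being removed by chromatography.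

Step 6
Reactants: 11 (2R)-1-[(S)-tert-butylsulfinyl]-2-[3-methoxy-6-(methoxymethoxy)-2,4-di(propan-2-yloxy)phenyl]pyrrolidine
Product: 13 (2R)-2-[3-methoxy-6-(methoxymethoxy)-2,4-di(propan-2-yloxy)phenyl]-1-methylpyrrolidine, via pyrrolidine hydrochloride 12 (not isolated)
Conditions: HCl (4 M in dioxane, 2.5 equiv), MeOH, 0 °C, 20 min; concentrate; then Et3N, 37% aq. HCHO, NaBH(OAc)3, ClCH2CH2Cl, rt
Reagents that add atoms: formaldehyde, C=O
Why: Acidic methanolysis cleaves the N–S bond of the auxiliary within minutes at 0 °C (faster than the aryl MOM ether and too cold for benzylic C–N ionisation), and the free secondary amine is methylated by reductive amination, neither operation touching the stereocentre.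

Step 7
Reactants: 14 1-(benzyloxy)-4-ethynylbenzene
Product: 16 3-[4-(benzyloxy)phenyl]-N-methoxy-N-methylprop-2-ynamide, via lithium acetylide 15 (not isolated)
Conditions: n-BuLi, THF, −78 °C; then ClC(O)N(OMe)Me, −78 °C → rt
Reagents that add atoms: N-methoxy-N-methylcarbamoyl chloride, CON(C)C(Cl)=O
Why: Deprotonation of the terminal alkyne and acyl substitution at the carbamoyl chloride give the alkynyl Weinreb amide (rings B and the C2–C4 carbons of ring C in one piece).

Step 8
Reactants: 13 (2R)-2-[3-methoxy-6-(methoxymethoxy)-2,4-di(propan-2-yloxy)phenyl]-1-methylpyrrolidine; 16 3-[4-(benzyloxy)phenyl]-N-methoxy-N-methylprop-2-ynamide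
Product: 19 3-[4-(benzyloxy)phenyl]-1-{3-methoxy-6-(methoxymethoxy)-5-[(2R)-1-methylpyrrolidin-2-yl]-2,4-di(propan-2-yloxy)phenyl}prop-2-yn-1-one, via aryllithium 17 (not isolated), via lithium carbinolamine adduct 18 (not isolated)
Conditions: n-BuLi (1.1 equiv), THF, 0 °C, 1 h; then 16, −78 °C → 0 °C; then H2O
Reagents that add atoms: none
Why: A second MOM-directed ortho-lithiation takes the only ring hydrogen left (flanked by OMOM and O-i-Pr), and Weinreb ketone synthesis stops at the ynone because the N-methoxy-N-methyl chelate only collapses on work-up.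

Step 9
Reactants: 19 3-[4-(benzyloxy)phenyl]-1-{3-methoxy-6-(methoxymethoxy)-5-[(2R)-1-methylpyrrolidin-2-yl]-2,4-di(propan-2-yloxy)phenyl}prop-2-yn-1-one
Product: 21 2-[4-(benzyloxy)phenyl]-6-methoxy-8-[(2R)-1-methylpyrrolidin-2-yl]-5,7-di(propan-2-yloxy)-4H-chromen-4-one, via hydroxyaryl ynone 20 (not isolated)
Conditions: HCl (3 M in MeOH), rt → 40 °C
Reagents that add atoms: none
Why: Acidic methanolysis of the carbonyl-flanked MOM ether frees only the C8a oxygen, which closes onto the acid-activated ynone in 6-endo fashion (oxa-Michael cyclisation to the flavone) while O5 is still blocked, and the acyl-deactivated ring keeps the stereocentre from ionising.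

Step 10
Reactants: 21 2-[4-(benzyloxy)phenyl]-6-methoxy-8-[(2R)-1-methylpyrrolidin-2-yl]-5,7-di(propan-2-yloxy)-4H-chromen-4-one
Product: 22 5,7-dihydroxy-2-(4-hydroxyphenyl)-6-methoxy-8-[(2R)-1-methylpyrrolidin-2-yl]-4H-chromen-4-one
Conditions: BCl3 (8 equiv), CH2Cl2, −78 °C → 0 °C; then H2O, 0 °C
Reagents that add atoms: none
Why: Lewis-acid ether cleavage by BCl3 removes the carbonyl-chelated 5-O-isopropyl, the 7-O-isopropyl and the benzyl group (secondary and benzylic C–O bonds) much faster than the primary methyl ether, and the low temperature protects the benzylic C–N stereocentre.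

## Compound list

1 | 2-methoxybenzene-1,3-diol | COc1c(O)cccc1O | starting material
2 | 2-methoxy-1,3-di(propan-2-yloxy)benzene | COc1c(OC(C)C)cccc1OC(C)C | intermediate
3 | 2-[4-methoxy-3,5-di(propan-2-yloxy)phenyl]-4,4,5,5-tetramethyl-1,3,2-dioxaborolane | COc1c(OC(C)C)cc(B2OC(C)(C)C(C)(C)O2)cc1OC(C)C | intermediate
4 | 4-methoxy-3,5-di(propan-2-yloxy)phenol | COc1c(OC(C)C)cc(O)cc1OC(C)C | intermediate
5 | 2-methoxy-5-(methoxymethoxy)-1,3-di(propan-2-yloxy)benzene | COCOc1cc(OC(C)C)c(OC)c(OC(C)C)c1 | intermediate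
6 | 4-chlorobutanal | O=CCCCCl | starting material
7 | (S)-2-methylpropane-2-sulfinamide | CC(C)(C)[S@](=O)N | starting material
8 | (S)-N-[(E)-4-chlorobutylidene]-2-methylpropane-2-sulfinamide | CC(C)(C)[S@](=O)/N=C/CCCCl | intermediate
9 | [3-methoxy-6-(methoxymethoxy)-2,4-di(propan-2-yloxy)phenyl]lithium | [Li]c1c(OCOC)cc(OC(C)C)c(OC)c1OC(C)C | intermediate
10 | N-lithio (S)-N-{(1R)-4-chloro-1-[3-methoxy-6-(methoxymethoxy)-2,4-di(propan-2-yloxy)phenyl]butyl}-2-methylpropane-2-sulfinamide | COCOc1cc(OC(C)C)c(OC)c(OC(C)C)c1[C@H](N([Li])[S@@](=O)C(C)(C)C)CCCCl | intermediate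
11 | (2R)-1-[(S)-tert-butylsulfinyl]-2-[3-methoxy-6-(methoxymethoxy)-2,4-di(propan-2-yloxy)phenyl]pyrrolidine | COCOc1cc(OC(C)C)c(OC)c(OC(C)C)c1[C@H]2CCCN2[S@@](=O)C(C)(C)C | intermediate
12 | (2R)-2-[3-methoxy-6-(methoxymethoxy)-2,4-di(propan-2-yloxy)phenyl]pyrrolidine hydrochloride | COCOc1cc(OC(C)C)c(OC)c(OC(C)C)c1[C@H]2CCCN2.Cl | intermediate
13 | (2R)-2-[3-methoxy-6-(methoxymethoxy)-2,4-di(propan-2-yloxy)phenyl]-1-methylpyrrolidine | COCOc1cc(OC(C)C)c(OC)c(OC(C)C)c1[C@H]2CCCN2C | intermediate
14 | 1-(benzyloxy)-4-ethynylbenzene | C#Cc1ccc(OCc2ccccc2)cc1 | starting material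
15 | lithium 2-[4-(benzyloxy)phenyl]ethyn-1-ide | [Li]C#Cc1ccc(OCc2ccccc2)cc1 | intermediate
16 | 3-[4-(benzyloxy)phenyl]-N-methoxy-N-methylprop-2-ynamide | CON(C)C(=O)C#Cc1ccc(OCc2ccccc2)cc1 | intermediate
17 | {3-methoxy-6-(methoxymethoxy)-5-[(2R)-1-methylpyrrolidin-2-yl]-2,4-di(propan-2-yloxy)phenyl}lithium | COCOc1c([Li])c(OC(C)C)c(OC)c(OC(C)C)c1[C@H]2CCCN2C | intermediate
18 | lithium 3-[4-(benzyloxy)phenyl]-1-[methoxy(methyl)amino]-1-{3-methoxy-6-(methoxymethoxy)-5-[(2R)-1-methylpyrrolidin-2-yl]-2,4-di(propan-2-yloxy)phenyl}prop-2-yn-1-olate (either configuration at the carbinolamine carbon) | COCOc1c(C(O[Li])(N(C)OC)C#Cc3ccc(OCc4ccccc4)cc3)c(OC(C)C)c(OC)c(OC(C)C)c1[C@H]2CCCN2C | intermediate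
19 | 3-[4-(benzyloxy)phenyl]-1-{3-methoxy-6-(methoxymethoxy)-5-[(2R)-1-methylpyrrolidin-2-yl]-2,4-di(propan-2-yloxy)phenyl}prop-2-yn-1-one | COCOc1c(C(=O)C#Cc3ccc(OCc4ccccc4)cc3)c(OC(C)C)c(OC)c(OC(C)C)c1[C@H]2CCCN2C | intermediate
20 | 3-[4-(benzyloxy)phenyl]-1-{2-hydroxy-5-methoxy-3-[(2R)-1-methylpyrrolidin-2-yl]-4,6-di(propan-2-yloxy)phenyl}prop-2-yn-1-one | Oc1c(C(=O)C#Cc3ccc(OCc4ccccc4)cc3)c(OC(C)C)c(OC)c(OC(C)C)c1[C@H]2CCCN2C | intermediate
21 | 2-[4-(benzyloxy)phenyl]-6-methoxy-8-[(2R)-1-methylpyrrolidin-2-yl]-5,7-di(propan-2-yloxy)-4H-chromen-4-one | COc1c(OC(C)C)c([C@H]2CCCN2C)c2oc(-c3ccc(OCc4ccccc4)cc3)cc(=O)c2c1OC(C)C | intermediate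
22 | 5,7-dihydroxy-2-(4-hydroxyphenyl)-6-methoxy-8-[(2R)-1-methylpyrrolidin-2-yl]-4H-chromen-4-one | COc1c(O)c([C@H]2CCCN2C)c2oc(-c3ccc(O)cc3)cc(=O)c2c1O | target

## Step count and risks

Total step count: 10 (steps 4 and 7 make the two side fragments).
Longest linear sequence: 8 steps (1, 2, 3, 5, 6, 8, 9, 10), from 1 to 22.

**Step 5** is the most likely to fail. The hindered aryllithium may deprotonate the enolisable sulfinimine instead of adding, and the facial selectivity may be modest or run the other way. The fallback sets out from 5 and comes back at 13. NBS (MeCN, 0 °C) brominates one of the two equivalent ring positions of 5 to give 2-bromo-4-methoxy-1-(methoxymethoxy)-3,5-di(propan-2-yloxy)benzene F1. Separately, N-Boc-pyrrolidine is deprotonated enantioselectively (s-BuLi, (−)-sparteine, MTBE, −78 °C) to tert-butyl (2S)-2-lithiopyrrolidine-1-carboxylate F2. ZnCl2 converts this with retention into tert-butyl (2S)-2-(chlorozincio)pyrrolidine-1-carboxylate F3. Negishi coupling of F3 with F1 (Pd(OAc)2, t-Bu3P·HBF4, rt) gives, again with retention, tert-butyl (2R)-2-[3-methoxy-6-(methoxymethoxy)-2,4-di(propan-2-yloxy)phenyl]pyrrolidine-1-carboxylate F4. Here the stereocentre comes from asymmetric deprotonation, not from an auxiliary. LiAlH4 (THF, reflux) reduces the carbamate of F4 to the N-methyl group, which is 13; steps 4 to 6 then drop out.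

**Step 6** may lose the MOM ether (needed as directing group in step 8) during the acidic N–S cleavage. The fallback sets out from 11 and comes back at 13. HCl in MeOH at rt is run until both the sulfinyl and the MOM group are gone, giving 4-methoxy-2-[(2R)-pyrrolidin-2-yl]-3,5-di(propan-2-yloxy)phenol hydrochloride F5. Reductive methylation (Et3N, aq. HCHO, NaBH(OAc)3) gives 4-methoxy-2-[(2R)-1-methylpyrrolidin-2-yl]-3,5-di(propan-2-yloxy)phenol F6. The phenoxide of F6 (NaH, THF, 0 °C) is then re-protected with MOMCl to give 13.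

**Step 8** may fail because the doubly ortho-substituted aryllithium adds slowly, or in conjugate fashion, to the alkynyl Weinreb amide. The fallback sets out from 13 and comes back at 19. Aryllithium 17 is trapped with the small electrophile DMF to give 3-methoxy-6-(methoxymethoxy)-5-[(2R)-1-methylpyrrolidin-2-yl]-2,4-di(propan-2-yloxy)benzaldehyde F7. Lithium acetylide 15 (from 14 and n-BuLi) adds to F7 to give 3-[4-(benzyloxy)phenyl]-1-{3-methoxy-6-(methoxymethoxy)-5-[(2R)-1-methylpyrrolidin-2-yl]-2,4-di(propan-2-yloxy)phenyl}prop-2-yn-1-ol F8 (both carbinol epimers, which does not matter). MnO2 (CH2Cl2, rt) oxidises F8 to ynone 19.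

## Further compounds

F1 | step 5 | 2-bromo-4-methoxy-1-(methoxymethoxy)-3,5-di(propan-2-yloxy)benzene | COCOc1cc(OC(C)C)c(OC)c(OC(C)C)c1Br
F2 | step 5 | tert-butyl (2S)-2-lithiopyrrolidine-1-carboxylate | [Li][C@H]1CCCN1C(=O)OC(C)(C)C
F3 | step 5 | tert-butyl (2S)-2-(chlorozincio)pyrrolidine-1-carboxylate | Cl[Zn][C@H]1CCCN1C(=O)OC(C)(C)C
F4 | step 5 | tert-butyl (2R)-2-[3-methoxy-6-(methoxymethoxy)-2,4-di(propan-2-yloxy)phenyl]pyrrolidine-1-carboxylate | COCOc1cc(OC(C)C)c(OC)c(OC(C)C)c1[C@H]2CCCN2C(=O)OC(C)(C)C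
F5 | step 6 | 4-methoxy-2-[(2R)-pyrrolidin-2-yl]-3,5-di(propan-2-yloxy)phenol hydrochloride | Oc1cc(OC(C)C)c(OC)c(OC(C)C)c1[C@H]2CCCN2.Cl
F6 | step 6 | 4-methoxy-2-[(2R)-1-methylpyrrolidin-2-yl]-3,5-di(propan-2-yloxy)phenol | Oc1cc(OC(C)C)c(OC)c(OC(C)C)c1[C@H]2CCCN2C
F7 | step 8 | 3-methoxy-6-(methoxymethoxy)-5-[(2R)-1-methylpyrrolidin-2-yl]-2,4-di(propan-2-yloxy)benzaldehyde | COCOc1c(C=O)c(OC(C)C)c(OC)c(OC(C)C)c1[C@H]2CCCN2C
F8 | step 8 | 3-[4-(benzyloxy)phenyl]-1-{3-methoxy-6-(methoxymethoxy)-5-[(2R)-1-methylpyrrolidin-2-yl]-2,4-di(propan-2-yloxy)phenyl}prop-2-yn-1-ol | COCOc1c(C(O)C#Cc3ccc(OCc4ccccc4)cc3)c(OC(C)C)c(OC)c(OC(C)C)c1[C@H]2CCCN2C
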